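**Retrosynthetic overview**

- The target is cut at the Ar–CH2 bond (arene C6 to side-chain C1). This gives 2-hydroxy-4-methoxybenzoic acid, which has only one free ortho C–H, and (R)-1-iodotridecan-2-yl acetate. They are joined last in a blue-light-driven, carboxylate-directed ruthenium-catalysed C–H alkylation that needs no protecting groups.
- (R)-1-Iodotridecan-2-yl acetate comes from (R)-1-chlorotridecan-2-yl acetate by Finkelstein exchange. The chloro acetate comes from (R)-epichlorohydrin and decylmagnesium bromide by copper-catalysed epoxide opening with acetylation in the same flask.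
- The single stereocentre is C2 of (R)-epichlorohydrin, which becomes the acetoxy carbon. None of its bonds is broken in any step.
- No ring is formed. The benzene ring is bought with OH, OMe and CO2H already in place.

Assumption: the SMILES is read as the (R)-acetate, 2-[(2R)-2-acetoxytridecyl]-6-hydroxy-4-methoxybenzoic acid; (R)-epichlorohydrin, decylmagnesium bromide solution and 2-hydroxy-4-methoxybenzoic acid are catalogue items.

**Route**

Step 1
Reactants: 1 (R)-epichlorohydrin; 2 decylmagnesium bromide
Product: 4 (R)-1-chlorotridecan-2-yl acetate, via bromomagnesium (R)-1-chlorotridecan-2-olate 3 (not isolated)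
Conditions: 1 (1.2 equiv), CuI (5 mol %), THF/Et2O, −40 → −20 °C, 2 h; then Ac2O (1.5 equiv), DMAP (5 mol %), −20 °C → rt; aq. NH4Cl
Reagents that add atoms: acetic anhydride, CC(=O)OC(C)=O
Why: Copper-catalysed Grignard epoxide opening is an SN2 attack at the unsubstituted ring CH2, so the C–O bond of the stereocentre and the C–Cl bond stay intact and the (R) centre of 1 is carried over unchanged; the magnesium alkoxide 3 is then O-acetylated (DMAP-catalysed acyl transfer) in the same flask before it can close to an epoxide.

Step 2
Reactants: 4 (R)-1-chlorotridecan-2-yl acetate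
Product: 5 (R)-1-iodotridecan-2-yl acetate
Conditions: NaI (4 equiv), 2-butanone, reflux, 24 h, dark
Reagents that add atoms: sodium iodide, [Na+].[I-]
Why: Finkelstein reaction, an SN2 halide exchange at the primary carbon driven by precipitation of NaCl; the neutral conditions leave the acetate alone and the stereocentre is not a reacting centre.

Step 3
Reactants: 5 (R)-1-iodotridecan-2-yl acetate; 6 2-hydroxy-4-methoxybenzoic acid
Product: 7 2-[(2R)-2-acetoxytridecyl]-6-hydroxy-4-methoxybenzoic acid (target)
Conditions: 6 (2.0 equiv), [RuCl2(p-cymene)]2 (5 mol %), KOAc (30 mol %), 4,4′-di-tert-butyl-2,2′-bipyridine (10 mol %), K2CO3 (1.5 equiv), 1,4-dioxane, 450 nm LEDs, N2, 30 °C, 24 h; then cold 1 M HCl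
Reagents that add atoms: none
Why: Proposed new method: a light-driven, carboxylate-directed ortho-C–H alkylation in which the potassium salt of 6 binds divalent ruthenium through its carboxylate and undergoes acetate-assisted C–H metalation at C6 (the only free ortho position) to a five-membered aryl–ruthenium carboxylate chelate; the diimine co-ligand gives this ruthenacycle a visible metal-to-ligand charge-transfer band, so under 450 nm light it reduces the C–I bond of 5 by inner-sphere single-electron transfer, the primary β-acetoxyalkyl radical rebounds to trivalent ruthenium, and C(sp2)–C(sp3) reductive elimination from the tetravalent aryl(alkyl)ruthenium species forms the Ar–CH2 bond and returns divalent ruthenium; radical and metal sit only on C1, so the (R) centre at C2 is never touched, and working at 30 °C keeps carboxylate O-alkylation, acetate loss and lactonisation out; the closest known reaction type is the visible-light-induced ruthenium-catalysed ortho-C–H alkylation and benzylation of arenes bearing nitrogen directing groups with alkyl halides (photo-excited ruthenacycle, single-electron transfer, radical rebound), together with thermal ruthenium-catalysed carboxylate-directed ortho-C–H arylation and allylation of benzoic acids; new here are a free salicylic acid as directing group under photochemical conditions and an unactivated, enantiopure β-acyloxy primary alkyl iodide as partner.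

**Compound list**

1 | (R)-epichlorohydrin, (2R)-2-(chloromethyl)oxirane | ClC[C@H]1CO1 | starting material
2 | decylmagnesium bromide (C10H21MgBr, solution in Et2O) | CCCCCCCCCC[Mg]Br | starting material
3 | bromomagnesium (R)-1-chlorotridecan-2-olate (not isolated) | CCCCCCCCCCC[C@H](CCl)O[Mg]Br | intermediate
4 | (R)-1-chlorotridecan-2-yl acetate | CCCCCCCCCCC[C@H](CCl)OC(C)=O | intermediate
5 | (R)-1-iodotridecan-2-yl acetate | CCCCCCCCCCC[C@H](CI)OC(C)=O | intermediate
6 | 2-hydroxy-4-methoxybenzoic acid (4-methoxysalicylic acid) | COc1ccc(C(=O)O)c(O)c1 | starting material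
7 | 2-[(2R)-2-acetoxytridecyl]-6-hydroxy-4-methoxybenzoic acid | CCCCCCCCCCC[C@H](Cc1cc(OC)cc(O)c1C(=O)O)OC(C)=O | target

**Totals**

Total step count: 3. Longest linear sequence: 3 (1 → 4 → 5 → 7).

**Steps most likely to fail, with fallbacks**

Step 3 (highest risk, the new step). Possible failure modes:
- the salicylate binds ruthenium as an O,O-chelate and stops C–H metalation;
- the carboxylate ruthenacycle absorbs too weakly at 450 nm;
- β-acetoxy or β-hydride elimination from the alkylruthenium species gives tridec-1-ene or an enol acetate;
- the radical abstracts hydrogen from dioxane;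
- the carboxylate is O-alkylated by 5.

The fallback uses known chemistry only. It sets out from 4 and comes back to the route at 7. K2CO3 in MeOH at rt removes the acetate and closes the chlorohydrin to (R)-1,2-epoxytridecane F6, with the C–O bond of the stereocentre untouched. Commercial 3,5-dimethoxyphenylmagnesium chloride (COc1cc(OC)cc([Mg]Cl)c1) with CuI (10 mol %) in THF at −30 °C opens F6 at the terminal carbon to (R)-1-(3,5-dimethoxyphenyl)tridecan-2-ol F7. Ac2O, pyridine and DMAP give (R)-1-(3,5-dimethoxyphenyl)tridecan-2-yl acetate F8. Vilsmeier–Haack formylation (POCl3, DMF, 0 → 60 °C) puts the aldehyde ortho to the side chain and para to a methoxy group, giving (R)-1-(2-formyl-3,5-dimethoxyphenyl)tridecan-2-yl acetate F9; the minor isomer formylated between the two methoxy groups is removed by chromatography. BCl3 in CH2Cl2 (−78 → 0 °C) cleaves only the methoxy group chelated to the aldehyde, and the acetate survives at this temperature, giving (R)-1-(2-formyl-3-hydroxy-5-methoxyphenyl)tridecan-2-yl acetate F10. Lindgren–Pinnick oxidation (NaClO2, NaH2PO4, 2-methyl-2-butene, t-BuOH/H2O) then gives 7.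

Step 2. The SN2 exchange at a β-branched, β-oxygenated primary chloride may be slow, and prolonged heating could allow acetoxy participation (regio-scrambling) or elimination.

The fallback replaces the chloride by a sulfonate from the start. It sets out from 2 and comes back at 5. Commercial (R)-glycidyl tosylate (Cc1ccc(cc1)S(=O)(=O)OC[C@H]1CO1) is opened at the epoxide CH2 by 2 (1.0 equiv) with CuI (5 mol %) in THF at −40 °C, giving (R)-2-hydroxytridecyl 4-methylbenzenesulfonate F4. Ac2O and pyridine give (R)-2-acetoxytridecyl 4-methylbenzenesulfonate F5. NaI in acetone at 50 °C displaces the much better tosylate leaving group under mild conditions to give 5.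

Step 1. The magnesium alkoxide 3 may close to the epoxide or undergo halide exchange before acetylation, or the copper-catalysed opening may give mixtures with this Grignard reagent.

The fallback builds the chain by alkynylation and hydrogenation. It sets out from 1 and comes back at 4. Dec-1-yne and n-BuLi in THF at −78 °C give lithium dec-1-ynide F1. With BF3·OEt2 this opens 1 at the epoxide CH2 at −78 °C, which is too cold for the chlorohydrin to close, giving (R)-1-chlorotridec-4-yn-2-ol F2. Ac2O, pyridine and DMAP give (R)-1-chlorotridec-4-yn-2-yl acetate F3. Hydrogenation (H2 1 atm, Pd/C, EtOAc) saturates the alkyne without touching the primary chloride or the homopropargylic acetate and gives 4.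

**Further compounds**

F1 | step 1 | lithium dec-1-ynide | [Li]C#CCCCCCCCC
F2 | step 1 | (R)-1-chlorotridec-4-yn-2-ol | CCCCCCCCC#CC[C@H](CCl)O
F3 | step 1 | (R)-1-chlorotridec-4-yn-2-yl acetate | CCCCCCCCC#CC[C@H](CCl)OC(C)=O
F4 | step 2 | (R)-2-hydroxytridecyl 4-methylbenzenesulfonate | CCCCCCCCCCC[C@H](COS(=O)(=O)c1ccc(C)cc1)O
F5 | step 2 | (R)-2-acetoxytridecyl 4-methylbenzenesulfonate | CCCCCCCCCCC[C@H](COS(=O)(=O)c1ccc(C)cc1)OC(C)=O
F6 | step 3 | (R)-1,2-epoxytridecane, (2R)-2-undecyloxirane | CCCCCCCCCCC[C@@H]1CO1
F7 | step 3 | (R)-1-(3,5-dimethoxyphenyl)tridecan-2-ol | CCCCCCCCCCC[C@H](Cc1cc(OC)cc(OC)c1)O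
F8 | step 3 | (R)-1-(3,5-dimethoxyphenyl)tridecan-2-yl acetate | CCCCCCCCCCC[C@H](Cc1cc(OC)cc(OC)c1)OC(C)=O
F9 | step 3 | (R)-1-(2-formyl-3,5-dimethoxyphenyl)tridecan-2-yl acetate | CCCCCCCCCCC[C@H](Cc1cc(OC)cc(OC)c1C=O)OC(C)=O
F10 | step 3 | (R)-1-(2-formyl-3-hydroxy-5-methoxyphenyl)tridecan-2-yl acetate | CCCCCCCCCCC[C@H](Cc1cc(OC)cc(O)c1C=O)OC(C)=O
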